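The data are calculated on assumed constants, noise included.

The south flask holds more partner than starting material, 34.2 mM against 19 mM, yet its product lies flat near 27.0 %, with 72.5 % of the starting material unused. My next charge hangs on what stopped it.

the same everywhere: starting material 19 mM; partner 34.2 mM; free catalyst 0.47 mM
- south: the very flask that is asked about, followed so far
- flask: time 1.5 h

- south (time / min: product / %, starting material / %): 4.00: 13.4, 85.5; 12.0: 23.3, 77.0; 20.0: 25.7, 73.6; 30.0: 27.3, 73.0; 40.0: 27.0, 72.8; 60.0: 27.4, 72.1; 80.0: 26.4, 72.1

(standard deviation of a reading: 0.5 percentage points)

- beta: at 1.5 h add partner, 50.0 % of the amount charged, then wait 50 min
- eta: at 1.5 h take out 90 % of the product then present, then wait 50 min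
- delta: change nothing and wait 50 min more
- zeta: at 1.5 h add free catalyst, 50.0 % of the amount charged, then wait 50 min

- what is taken out of product is counted as made
- additions bring no volume worth counting

- product, in percent of the starting material first charged, at 1.5 h
- the remedy with the largest gain of product, or "none" below 2 percentage points (beta / eta / delta / zeta / none)
- product present, with what was taken out counted in, in percent of the starting material first charged, after eta
- product present, with what was taken out counted in, in percent of the starting material first charged, after zeta

These readings do not show what stopped the flask, and none of them follows the partner. So I wager on a side loss of partner, first order in partner, beside a product rate proportional to partner times A, the concentration of starting material. Then a share A/(A+H) of the partner used makes product, where H, here 90.4 mM, is the even-split concentration, the A at which partner goes equally to product and to loss. It is the inverse of a selectivity factor, and I get it from the integrated rule: partner used = starting material used + H × ln(A before / A after), with the partner used set equal to its charge. H is a reading, and it stands above the charge of starting material, so the south flask starts with a share of 17.4 % to product.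

The decision follows. Waiting, taking out product and adding catalyst bring no partner, so I reckon 27.0 % for now and for both eta and zeta. Beta brings 17.1 mM of partner onto 13.8 mM of starting material, and the rule gives a gain of 11 percentage points, above the 2 points bar. The south readings reach half of their plateau by 4.00 min, far inside the 50 min wait. I charge partner.

The forecast gave 27 % for now, eta as best, 43 % after eta and 27.5 % after zeta: “Equilibrium is my working assumption, and eta has the largest expected gain, so I choose eta.”

The flask gives 26.8 % now, and beta is best, gaining 12 points, while eta and zeta stay at 26.8 % and 26.8 %.

    partner → decomposed reagent (k = 0.00229 s⁻¹)
    starting material + free catalyst ⇌ catalyst intermediate A (K = 19.9 M⁻¹, k = 536 M⁻¹ s⁻¹)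
    partner + catalyst intermediate B ⇌ catalyst intermediate C (K = 20.8 M⁻¹, k = 60.4 M⁻¹ s⁻¹)
    catalyst intermediate C → free catalyst + product (k = 0.595 s⁻¹)
    catalyst intermediate A ⇌ catalyst intermediate B (K = 0.400, k = 1.62 s⁻¹)

At 90.0 min the south flask holds 29.1 mM of decomposed reagent against 5.10 mM of product, and partner, the limiting reagent, stands at 0 % of its charge. The catalyst is 100 % still able to turn over, with 72.3 % of it free. In the neighbour flask charged with 140 mM of partner, H and the same rule give 75.2 % product; the computed flask gives 72.9 %.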